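(The numbers in the tables are simulated on assumed constants; noise was put on by code.)

Read the four flasks below on one clock, since they share their starting material, catalyst and added ligand charges.

common to all: starting material 0.030 M; catalyst 0.22 mol%; added ligand 0.23 mM

| charge | partner | second substrate | remark | time |
|---|---|---|---|---|
| summer | 4.4 equiv | 1 equiv | run made earlier |  |
| midnight | 9.5 equiv | 1 equiv | run made earlier |  |
| Sunday's | 2.00 equiv | 1.00 equiv |  | 12 min |
| Monday's | 8.00 equiv | 1.00 equiv |  | 12 min |

| run | time / min | target / % | starting material / % |
|---|---|---|---|
| summer | 1.33 | 25.0 | 76.2 |
| summer | 2.50 | 34.7 | 65.5 |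
| summer | 4.00 | 42.7 | 56.0 |
| summer | 5.00 | 49.3 | 54.2 |
| summer | 6.00 | 50.9 | 48.8 |
| midnight | 1.33 | 45.9 | 54.2 |
| midnight | 2.50 | 62.3 | 39.1 |
| midnight | 4.00 | 73.5 | 28.7 |
| midnight | 5.00 | 76.2 | 22.1 |
| midnight | 6.00 | 81.8 | 18.2 |

(readings scatter by 1 percentage point)

- the flask that ends with the higher amount of target, in percent of the starting material charged, or "neither" when 2 percentage points or less lies between them (Sunday's / Monday's / neither)
- final target, as a percentage of the starting material charged, in Sunday's
- final target, as a percentage of the starting material charged, in Monday's

- steps thought possible: starting material + partner + catalyst -> catalyst + target; second substrate + partner + catalyst -> catalyst + second product; catalyst + added ligand <-> idle complex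

I assume the steps as written: starting material disappears in proportion to itself and to partner, under a catalyst activity common to these flasks. In midnight, I take mean partner as the charge, less 1 equiv for second substrate, less 0.5 of the starting material used, which gives 8.09. With 18.2% left at 6.00 min, the logarithm of one over that fraction, divided by mean partner, reads 0.211. Carrying on the pace seen from 2.50 min to 6.00 min gives 0.373 at 12 min. I call this the partner clock: the logarithm of one over the fraction left, per equivalent of mean partner.

Monday's is nearly pseudo-first-order. Mean partner is about 6.50, so the clock gives 91.1% of target.

Sunday's partner just covers both substrates, so I solve the two ends. If second substrate keeps pace with starting material, partner stays at 2.00 equiv times the fraction left, and target is 42.7%. If second substrate goes at once, partner equals the fraction left, and target is 27.1%.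

The weak link is where Sunday's lies between these ends, and summer can place it. Its readings on the clock ask for a mean partner of 3.41, against 3.89 and 3.14 at the two ends. That is 64.6% of the way from keeping pace, so I commit to 32.6% for Sunday's.

The forecast says Monday's, with 41% for Sunday's and 90% for Monday's. It takes “selectivity about 1”, and its Sunday's figure stands above mine.

The flasks give 36.4% for Sunday's and 89.8% for Monday's, so the higher is Monday's.

    starting material + partner + catalyst → catalyst + target (k = 34000 M⁻² min⁻¹)
    second substrate + partner + catalyst → catalyst + second product (k = 1.00 × 10⁵ M⁻² min⁻¹)
    catalyst + added ligand ⇌ idle complex (K = 10000 M⁻¹, k = 1900 M⁻¹ min⁻¹)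

Sunday's 64% of starting material left reads on the clock as a mean partner of 1.21, between the 2.00 equiv charged and the 0.901 present at 12.0 min. The neighbouring flask is Sunday's with 0.400 equiv of second substrate. Its partner surplus over the two substrates is 0.600, which moves the ends to 40.0% and 45.5%. Summer's position between them gives 41.9%, and the neighbouring flask ends with 41.9% of target.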